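The data come from a simulation for substances that don't exist; scatter was added.

If J was charged short of G, zeta showed where G stopped: there [J]/[G] was 75.0%, G read 25.7% at the end against the 25.0% that J could not pair, and X peaked at a reading of 73.4%.

| flask | G | J | E | temperature | remark | time |
|---|---|---|---|---|---|---|
| epsilon | 0.015 M | 0.015 M | 5.9 µM | 25 °C | run made earlier |  |
| zeta | 0.020 M | 0.015 M | 5.9 µM | 25 °C | run made earlier |  |
| blue | 0.010 M | 0.0150 M | 1.5 µM |  | at 45 °C throughout | 10 d |
| ochre | 0.010 M | 0.0150 M | 5.9 µM |  | at 25 °C until 5.0 d, from then on at 45 °C | 10 d |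

| run | time / d | X / % | G / % |
|---|---|---|---|
| epsilon | 0.625 | 67.1 | 33.3 |
| epsilon | 1.25 | 87.9 | 9.2 |
| epsilon | 1.67 | 92.8 | 3.8 |
| epsilon | 2.50 | 95.0 | 0.9 |
| epsilon | 3.00 | 92.8 | 1.2 |
| epsilon | 4.00 | 92.4 | 0 |
| zeta | 0.625 | 58.0 | 41.5 |
| zeta | 1.25 | 69.6 | 25.9 |
| zeta | 1.67 | 73.4 | 25.1 |
| zeta | 2.50 | 70.5 | 25.1 |
| zeta | 3.00 | 69.4 | 24.3 |
| zeta | 4.00 | 66.1 | 25.7 |

(readings scatter by 1 percentage point)

1. the winner by amount of X, in percent of the G charged; "neither" if no more than 2 percentage points parts them (blue / ochre / neither)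
2. how much X is there at the end, in percent of the G charged: blue
3. how much X is there at the end, in percent of the G charged: ochre

- the analysis behind the earlier runs scatters by 1 percentage point, standard deviation
- the earlier runs do not show what temperature does; that part of a forecast is a guess
- no earlier run changes the charge of E; that part of a forecast is a guess

Blue and ochre shared one charge of G and of J, so they shared 100%: the roof, the smaller of the charged ratio [J]/[G] and the whole G charge, which is the ceiling the limiting reagent sets on X plus whatever X turns into. The roof told me how far, not how soon. Blue had a quarter of ochre's E, but epsilon's G read 0.9% by 2.50 d, and blue had 10 d.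

I took X as the roof less a small correction and reckoned the correction alone. Epsilon's roof was 100%, and with G reading 0%, its X read 7.6 percentage points under that roof at 4.00 d. In proportion to time, this put ochre 9.5 points under its roof at 5.0 d, so X near 90.5%. The runs were silent on heat. Blue spent 10 d at 45 °C, longer than ochre's 5.00 d, so I expected blue lower unless the gap levelled off, and the readings stopped at 4.00 d. I put no number on that.

The forecast did: 24% for blue, 43% for ochre, winner ochre, on the ground that “X then slowly disappears without returning G”.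

Blue ended with 72.2% of X and ochre with 72.3%, so the answer was neither. At 100 d blue still held 72.2% and ochre 72.2%. The gap under the roof was L: X plus L came to 100% in blue and 100% in ochre, which is the roof of 100%.

    G + E → D (k = 20000 M⁻¹ h⁻¹, Ea = 51.0 kJ mol⁻¹)
    Z → E + X (k = 2000 h⁻¹, Ea = 78.0 kJ mol⁻¹)
    J + D ⇌ Z (K = 23.0 M⁻¹, k = 3.10 × 10⁵ M⁻¹ h⁻¹, Ea = 40.0 kJ mol⁻¹, ΔH = 5.00 kJ mol⁻¹)
    X ⇌ L (K = 1.40, k = 0.00100 h⁻¹, Ea = 102 kJ mol⁻¹, ΔH = −51.0 kJ mol⁻¹)
    (constants at 25 °C)

In the neighbour with 0.025 M of G, otherwise ochre, the roof fell to 60.0%, and ochre's share of X under its roof gave 43.4%. The computed flask held 43.4% of X and 16.6% of L, with 40.0% of G unpaired.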